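**Remarks on the chemistry (assumptions)**

- Labels: the upper unit has rings A (benzo), C (pyran) and B (aryl); the lower unit has rings D (benzo), F (pyran) and E (aryl). Locants with a double prime belong to the lower unit. The chain carbons that become C2, C3 and C4 of ring C carry these labels from step 2 on.
- The aryne is generated from the silyl triflate in which SiMe3 and OTf have exchanged places (24). It gives the same aryne 25, cannot expel bromide on desilylation because silicon is not next to bromine, and is made without regiochemical ambiguity from 4-(benzyloxy)phenol. The structures of the oxetane and of the insertion product are consistent with the target and need no correction.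
- 17, 18 and 19 are carried as mixtures of C4 epimers (C4 is left undefined in their SMILES), because C4 becomes planar in step 12.
- NaOAc, not an amine, takes up HBr in the last step, because free amines slow the hydrogenolysis of benzyl ethers on palladium.

## Structural features

The target is a 4→6-linked biflavanoid: a 5-deoxy flavan-3-ol of the robinetinidol type (rings A, C, B) whose C4 is bonded to C6'' of the phloroglucinol ring D of (−)-epigallocatechin (rings D, F, E). Ring C carries three contiguous stereocentres, C2 (R), C3 (S) and C4 (S), with aryl B, the 3-hydroxyl and ring D alternating all-trans; ring F carries the 2,3-cis pair C2'' (R) and C3'' (R). Ring A has oxygen only at C7, so C5 is unsubstituted, and the interflavan bond sits at C6'' between two oxygens and not at the more reactive C8''. There are eleven free hydroxyls, nine phenolic, six of them in two air- and base-sensitive pyrogallol rings, and the doubly benzylic C4–C6'' bond is cleaved by acid. The real difficulty is ring C: the C4–aryl bond must go to the hindered C6'' with 3,4-trans control while C2 and C3 are set in absolute terms, and the usual flavan-4-yl cation chemistry is weakened by the missing 5-oxygen. The key step uses the fact that ring A gives ring C two adjacent carbons, C8a bonded to O1 and C4a bonded to C4: this vicinal C–O/C–C pattern is what an aryne leaves when it inserts into a C–O bond, and the other four ring atoms, O1–C2–C3–C4, are an oxetane. The empty C5 can hold a bromine that orients the aryne and is removed in the final hydrogenolysis.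

## Logic of the disconnections

27 ⇒ 26. Only bonds to protecting and auxiliary groups are cut: eleven O–benzyl bonds and the C–Br bonds at C5 and C8''. Benzyl is chosen because one hydrogenolysis removes ethers and halogens together without touching the C4–C6'' bond. The forward step must be buffered against the HBr it produces.

26 ⇒ 19 + 24 (through 25). The cuts are O1–C8a and C4–C4a, the two bonds that join ring A to ring C. Ring A leaves as a two-carbon aryne unit and ring C contracts to a four-membered ether in which C2 and C3 already have their final configuration. One stereocentre (C4) and two skeletal bonds are left for a single step. That step must deliver oxygen to the aryne carbon remote from bromine, break the C4–O and not the C2–O bond of 19, and close at C4 anti to the C3 benzyloxy group.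

19 ⇒ 17. The O1–C2 bond of the four-membered ring is cut, which returns an acyclic 1,3-diol. The ring oxygen is taken from C4 because only C2 must be stereodefined: displacement at C2 with inversion turns a syn C2/C3 relation, the one an auxiliary aldol gives most reliably, into the trans relation of 19. The forward step must sulfonylate the C2 hydroxyl in preference to the hindered C4 hydroxyl and displace it before the electron-rich benzylic centre ionises.

17 ⇒ 16 ⇒ 13 + 8. After the C4 carbinol is changed to a ketone, the C4–C6'' bond is cut between an acyl donor and a ring D carbanion. This is the convergent point: the whole lower unit is separated from a three-carbon piece that holds C2 and C3. The forward step needs ring D metalated at C6'' with C8'' inert, hence iodine at C6'' and bromine at C8'' in 13, and an acyl donor that reacts once and does not epimerise at C3.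

8 ⇒ 7 ⇒ 3 + 4, and 3 ⇒ 1 + 2. The amide is traced to the auxiliary imide and the C2–C3 bond is cut as an aldol. Both chain stereocentres then come from one reaction of a glycolate enolate with a non-enolisable aldehyde, which demands high syn and facial selectivity. The N–acyl cut leads to 1 and 2.

13 ⇒ 12 ⇒ 11 ⇒ 9. The C–I bond, the C–Br bond and six O–benzyl bonds are removed in turn. Rings D, F and E with both lower stereocentres are thus taken unchanged from 9. The demand is regiocontrol in the halogenations: bromine must go to the more reactive C8'' first so that iodine can only enter at C6''.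

24 ⇒ 21 ⇒ 20. The O–S and C–Si bonds are cut, then two C–Br bonds. A para-substituted phenol fixes all positions: both ortho positions are brominated, one bromine is traded for silicon by an oxygen-to-carbon silyl shift, and the other stays as the director in 25.

## Other disconnections considered

Alternative 1: The cut is the O1–C2 bond of the lower pyran ring F. In the forward step the cis-epoxide A2, which already contains the whole upper unit and has one free phenol on ring D, would be treated with camphorsulfonic acid; the phenol would open the epoxide at its benzylic carbon with inversion and give the 2,3-cis ring F of A1 with the lower 3-hydroxyl free.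
- In its favour: phenol opening of a benzylic epoxide is an established closure for flavan-3-ols, so on mechanistic precedent it is better than the chosen plan. A1 carries no halogen, so the end game would be a plain debenzylation without HBr, which is also better.
- Against it here: it takes apart the one part of the molecule that 9 supplies intact. A2 needs an enantioselective cis-epoxidation of a Z-1,3-diarylpropene, a ring D with one phenol differentiated from two others, and the complete upper unit with its C4–C6'' bond beforehand. The acid could open the epoxide through a benzylic cation, leaking into the 2,3-trans series, and it meets the ionisable interflavan bond.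
- Comparison: on structure it forms one C–O bond in a ring that need not be made and leaves ring C and C4 unsolved, whereas the chosen plan forms two skeletal bonds at the real difficulty. On step economy the de novo lower unit would cost far more than steps 4 to 6.

Alternative 2: The cuts are O1–C2 and C3–C4. A chiral phosphoric acid would dehydrate the ortho-hydroxybenzhydrol A4 to an ortho-quinone methide, and an oxa-Diels–Alder reaction with the (E)-styrylboronate A5 would give the all-trans 3-boryl chroman A3; C–B oxidation with retention and hydrogenolysis would follow.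
- In its favour: two bonds and all three stereocentres of ring C in one catalytic step from simple pieces (A4 from 14 and a suitably substituted salicylaldehyde). On stereocentres per step and on step count it is better than the chosen plan, by about three steps on paper, and it avoids the oxetane.
- Against it here: the methide carbon carries the doubly ortho-substituted ring D, which hinders the cycloaddition. An alkenylboronate is a weak 2π partner and may instead transfer its alkenyl group to C4 with loss of boron. The all-trans outcome needs both E-geometry transfer and exo/endo control, and the catalyst must control the face in the presence of the chiral lower unit. An extra peroxide oxidation is needed on an electron-rich substrate.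
- Comparison: on structure it is equal (same ring, same convergence). On mechanism the reaction class is better established than aryne insertion, but this substrate pairing is about as uncertain. The chosen plan fixes C2 and C3 by auxiliary control before the risky step, so that only C4 depends on it.

Alternative 3: The cut is C4–C4a. BF3·OEt2 would ionise the acyclic carbinol A7 (both epimers) to the ring D-stabilised cation, and the tethered 3-benzyloxyphenyl ether would close ring C through the carbon para to its benzyloxy group, giving A6.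
- In its favour: cationic cyclisation onto an arene is known chemistry, so on precedent it is better than the chosen plan. It is stereoconvergent at C4 in the same way and needs no bromine at C5. A7 could come from 17 by a Mitsunobu etherification with 3-(benzyloxy)phenol A8, so the linear length is equal and the total is two steps shorter.
- Against it here: the aryl ether must be formed at an electron-rich benzylic carbinol with clean inversion and in the presence of the C4 hydroxyl. Under the Lewis acid the long-lived cation can also be captured by ring B (five-membered ring) or lose a proton. The ortho/para choice on the tethered ring rests on sterics alone.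
- Comparison: it forms one bond and one ring against two bonds. In the chosen plan the attacking carbon is fixed by the aryne and its bromine, and the nucleophile is an aryl anion born next to the cation, which should outrun ring B.

Key step: step 12

## Route

Step 1
Reactants: 1 (R)-4-benzyloxazolidin-2-one; 2 benzyloxyacetyl chloride
Product: 3 (R)-4-benzyl-3-[(benzyloxy)acetyl]oxazolidin-2-one
Conditions: Et3N, DMAP (cat.), CH2Cl2, 0 °C → rt
Reagents that add atoms: none
Why: N-acylation of the oxazolidinone by the acid chloride under nucleophilic catalysis; no stereocentre is involved.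

Step 2
Reactants: 3 (R)-4-benzyl-3-[(benzyloxy)acetyl]oxazolidin-2-one; 4 3,4,5-tris(benzyloxy)benzaldehyde
Product: 7 (R)-4-benzyl-3-{(2R,3S)-2-(benzyloxy)-3-hydroxy-3-[3,4,5-tris(benzyloxy)phenyl]propanoyl}oxazolidin-2-one (syn aldol), via dibutylboron Z-enolate 5 (not isolated), via dibutylboron aldolate 6 (not isolated)
Conditions: Bu2BOTf, Et3N, CH2Cl2, −78 → 0 °C; 4, −78 → 0 °C; then pH 7 buffer, MeOH, H2O2, 0 °C
Reagents that add atoms: none
Why: Evans syn glycolate aldol: the Z-boron enolate 5 should react through a closed Zimmerman–Traxler chair on the face away from the auxiliary's benzyl group, setting C3 (R) and C2 (S) syn to each other. The aldehyde cannot enolise.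

Step 3
Reactants: 7 syn aldol imide
Product: 8 (2R,3S)-2-(benzyloxy)-3-hydroxy-N-methoxy-N-methyl-3-[3,4,5-tris(benzyloxy)phenyl]propanamide
Conditions: MeNHOMe·HCl, AlMe3, CH2Cl2, −20 → 0 °C
Reagents that add atoms: N,O-dimethylhydroxylamine hydrochloride, CNOC.Cl
Why: Weinreb amide formation by aluminium amide transamination, directed to the exocyclic carbonyl by the free β-hydroxyl; the auxiliary 1 is released for reuse and neither stereocentre is touched.

Step 4
Reactants: 9 (−)-epigallocatechin
Product: 11 3,5,7,3',4',5'-hexa-O-benzyl-(−)-epigallocatechin, via penta-O-benzyl ether 10 (not isolated)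
Conditions: BnBr, K2CO3, DMF, 0 °C → rt; then NaH, Bu4NI (cat.), 0 °C → rt
Reagents that add atoms: benzyl bromide, BrCc1ccccc1
Why: Williamson O-benzylation, first of the five phenols under carbonate, then of the secondary 3-hydroxyl as its sodium alkoxide in the same flask. The weak base in the first stage avoids the C2 epimerisation that flavan-3-ols with free phenols can undergo with strong base.

Step 5
Reactants: 11 hexa-O-benzyl-(−)-epigallocatechin
Product: 12 8-bromo-hexa-O-benzyl-(−)-epigallocatechin
Conditions: NBS, CH2Cl2, −78 → −20 °C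
Reagents that add atoms: N-bromosuccinimide, O=C1CCC(=O)N1Br
Why: Electrophilic aromatic bromination; in benzylated flavan-3-ols C8 of the phloroglucinol ring is the more reactive position, so one equivalent of NBS at low temperature should give the 8-bromide, which blocks C8.

Step 6
Reactants: 12 8-bromo-hexa-O-benzyl-(−)-epigallocatechin
Product: 13 8-bromo-6-iodo-hexa-O-benzyl-(−)-epigallocatechin
Conditions: NIS, CF3CO2H (cat.), CH2Cl2, 0 °C → rt, dark
Reagents that add atoms: N-iodosuccinimide, O=C1CCC(=O)N1I
Why: Electrophilic aromatic iodination at the only free position of ring D, still activated by three oxygens (ortho, ortho, para); ring E has no comparably activated position. The iodine is the handle for selective metalation.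

Step 7
Reactants: 13 8-bromo-6-iodo-hexa-O-benzyl-(−)-epigallocatechin; 8 Weinreb amide
Product: 16 (2R,3S)-2-(benzyloxy)-1-(8-bromo-hexa-O-benzylepigallocatechin-6-yl)-3-hydroxy-3-[3,4,5-tris(benzyloxy)phenyl]propan-1-one, via aryl Grignard reagent 14 (not isolated), via chloromagnesium alkoxide 15 (not isolated)
Conditions: 13, iPrMgCl·LiCl, THF, −30 °C; 8, iPrMgCl, THF, −30 °C; combine, −30 → 0 °C; aq. NH4Cl
Reagents that add atoms: none
Why: Iodine–magnesium exchange is much faster at C–I than at C–Br, so 14 should form with the C8'' bromide intact. Its acylation by the Weinreb amide (Weinreb ketone synthesis, hydroxyl masked as alkoxide 15) stops at the chelated tetrahedral adduct, so the ketone appears only on work-up and C3 is not epimerised.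

Step 8
Reactants: 16 β-hydroxy ketone
Product: 17 (1RS,2R,3S)-2-(benzyloxy)-1-(8-bromo-hexa-O-benzylepigallocatechin-6-yl)-3-[3,4,5-tris(benzyloxy)phenyl]propane-1,3-diol
Conditions: LiBH4, THF, −40 → 0 °C
Reagents that add atoms: none
Why: Hydride reduction of the hindered aryl ketone under aprotic conditions, chosen to avoid retro-aldol cleavage and C3 epimerisation. The new carbinol centre C4 needs no control because it becomes planar in step 12.

Step 9
Reactants: 17 1,3-diol (C4 epimers)
Product: 19 (2R,3R,4RS)-3-(benzyloxy)-4-(8-bromo-hexa-O-benzylepigallocatechin-6-yl)-2-[3,4,5-tris(benzyloxy)phenyl]oxetane (2,3-trans), via C2 monotosylate 18 (not isolated)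
Conditions: KOtBu (1 equiv), TsCl (1 equiv), THF, −20 °C; then KOtBu (1.2 equiv), −20 °C → rt
Reagents that add atoms: none
Why: Williamson oxetane synthesis: the C2 hydroxyl should be sulfonylated in preference to the C4 hydroxyl, which is flanked by two ortho benzyloxy groups. The C4 alkoxide then displaces the tosylate (4-exo-tet, SN2) with inversion at C2, turning the syn aldol relation into the 2,3-trans oxetane.

Step 10
Reactants: 20 4-(benzyloxy)phenol
Product: 21 4-(benzyloxy)-2,6-dibromophenol
Conditions: NBS (2.05 equiv), iPr2NH (cat.), CH2Cl2, 0 °C → rt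
Reagents that add atoms: N-bromosuccinimide, O=C1CCC(=O)N1Br
Why: Amine-catalysed ortho-selective electrophilic bromination of a phenol; the para position is blocked, so both positions ortho to the hydroxyl are brominated.

Step 11
Reactants: 21 4-(benzyloxy)-2,6-dibromophenol
Product: 24 4-(benzyloxy)-2-bromo-6-(trimethylsilyl)phenyl trifluoromethanesulfonate, via aryl trimethylsilyl ether 22 (not isolated), via lithium silylphenolate 23 (not isolated)
Conditions: (Me3Si)2NH, THF, 65 °C; n-BuLi, THF, −100 → −78 °C; Tf2O, −78 → 0 °C
Reagents that add atoms: hexamethyldisilazane, C[Si](C)(C)N[Si](C)(C)C; trifluoromethanesulfonic anhydride, O=S(=O)(OS(=O)(=O)C(F)(F)F)C(F)(F)F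
Why: O-silylation, bromine–lithium exchange of one of two equivalent bromides and a 1,3 oxygen-to-carbon silyl shift (retro-Brook rearrangement) give phenolate 23, which is triflated; this is the standard entry to ortho-silylaryl triflates. The aryllithium is meta to the remaining bromide and cannot eliminate it.

Step 12
Reactants: 19 trans-oxetane (C4 epimers); 24 4-(benzyloxy)-2-bromo-6-(trimethylsilyl)phenyl trifluoromethanesulfonate
Product: 26 5,8''-dibromo-undeca-O-benzyl-robinetinidol-(4α→6)-epigallocatechin (all-trans ring C; benzyl ethers at O7, O3, O3', O4', O5' and on all six oxygens of the lower unit; Br at C5 and C8''), via 5-(benzyloxy)-3-bromobenzyne 25 (not isolated)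
Conditions: 24 (3 equiv, slow addition), Bu4N[Ph3SiF2] (TBAT), toluene, 4 Å molecular sieves, 50 °C
Reagents that add atoms: none
Why: Proposed new method: fluoride converts 24 into aryne 25, in which the bromine (inductive pull and distortion of the triple bond) makes the remote aryne carbon (future C8a) the electrophilic one, so the oxetane oxygen of 19 should add there and the negative charge should develop on the carbon next to bromine (future C4a); the weak opposite bias of the benzyloxy group should be overridden. The resulting aryl anion/O-aryloxetanium zwitterion should ionise at C4, whose cation is stabilised by the two ortho and one para oxygens of ring D, whereas C2 has only the para oxygen of ring B; a concerted displacement is excluded because the breaking C4–O bond would lie inside the forming ring (6-endo-tet). Collapse of the ion pair then forms C4–C4a and closes ring C as a six-membered ring, formally a 6-exo-trig attack of the aryl anion on the cationic C4=ring D π system, so the net change is insertion of the aryne into the C4–O σ bond with a two-carbon ring expansion. The closest known reaction types are aryne insertion into the C–O bond of epoxides to give dihydrobenzofurans and the aryne-induced opening of cyclic ethers through O-aryloxonium intermediates that external nucleophiles intercept; here the aryl anion itself is the nucleophile. C2 and C3 are untouched and keep the trans relation of 19. The new stereocentre C4 is set in the ring closure: a chair-like transition state with aryl B, the C3 benzyloxy group and ring D all pseudo-equatorial should give bond formation anti to the C3 substituent (3,4-trans), and because the cation is planar both C4 epimers of 19 converge. The step needs the oxetane oxygen to win over ten benzyl ether oxygens (secured by the higher Lewis basicity of the strained ether), C–C collapse to win over proton transfer to the aryl anion (secured by an aprotic medium free of acidic C–H bonds and by anhydrous fluoride), and the ortho-bromoaryl anion to keep its bromide (secured by the fast intramolecular capture).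

Step 13
Reactants: 26 5,8''-dibromo undecabenzyl ether
Product: 27 robinetinidol-(4α→6)-epigallocatechin, (2R,3R)-6-[(2R,3S,4S)-3,7-dihydroxy-2-(3,4,5-trihydroxyphenyl)chroman-4-yl]-2-(3,4,5-trihydroxyphenyl)chromane-3,5,7-triol
Conditions: H2 (1 atm), Pd(OH)2/C, NaOAc, THF/MeOH/H2O, rt
Reagents that add atoms: none
Why: Catalytic hydrogenolysis should cleave the eleven benzyl ethers and reduce both aryl bromides (hydrodehalogenation) in one operation. NaOAc takes up the HBr so that the acid-labile C4–C6'' bond is not exposed to acid, and no stereocentre is affected.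

## Compound list

1 | (R)-4-benzyloxazolidin-2-one | O=C1N[C@H](Cc2ccccc2)CO1 | starting material
2 | benzyloxyacetyl chloride | O=C(Cl)COCc1ccccc1 | starting material
3 | (R)-4-benzyl-3-[(benzyloxy)acetyl]oxazolidin-2-one | O=C(COCc1ccccc1)N1[C@H](Cc2ccccc2)COC1=O | intermediate
4 | 3,4,5-tris(benzyloxy)benzaldehyde | O=Cc1cc(OCc2ccccc2)c(OCc2ccccc2)c(OCc2ccccc2)c1 | starting material
5 | dibutylboron Z-enolate of 3 | CCCCB(CCCC)O/C(=C\OCc1ccccc1)N1[C@H](Cc2ccccc2)COC1=O | intermediate (not isolated)
6 | dibutylboron aldolate of 7 | CCCCB(CCCC)O[C@@H](c1cc(OCc2ccccc2)c(OCc2ccccc2)c(OCc2ccccc2)c1)[C@@H](OCc1ccccc1)C(=O)N1[C@H](Cc2ccccc2)COC1=O | intermediate (not isolated)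
7 | (R)-4-benzyl-3-{(2R,3S)-2-(benzyloxy)-3-hydroxy-3-[3,4,5-tris(benzyloxy)phenyl]propanoyl}oxazolidin-2-one | O[C@@H](c1cc(OCc2ccccc2)c(OCc2ccccc2)c(OCc2ccccc2)c1)[C@@H](OCc1ccccc1)C(=O)N1[C@H](Cc2ccccc2)COC1=O | intermediate
8 | (2R,3S)-2-(benzyloxy)-3-hydroxy-N-methoxy-N-methyl-3-[3,4,5-tris(benzyloxy)phenyl]propanamide | O[C@@H](c1cc(OCc2ccccc2)c(OCc2ccccc2)c(OCc2ccccc2)c1)[C@@H](OCc1ccccc1)C(=O)N(C)OC | intermediate
9 | (−)-epigallocatechin | O[C@@H]1Cc2c(O)cc(O)cc2O[C@@H]1c1cc(O)c(O)c(O)c1 | starting material
10 | 5,7,3',4',5'-penta-O-benzyl-(−)-epigallocatechin (free 3-OH) | c1c(OCc3ccccc3)cc2c(c1OCc1ccccc1)C[C@@H](O)[C@@H](c1cc(OCc3ccccc3)c(OCc3ccccc3)c(OCc3ccccc3)c1)O2 | intermediate (not isolated)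
11 | 3,5,7,3',4',5'-hexa-O-benzyl-(−)-epigallocatechin | c1c(OCc3ccccc3)cc2c(c1OCc1ccccc1)C[C@@H](OCc1ccccc1)[C@@H](c1cc(OCc3ccccc3)c(OCc3ccccc3)c(OCc3ccccc3)c1)O2 | intermediate
12 | 8-bromo-hexa-O-benzyl-(−)-epigallocatechin | c1c(OCc3ccccc3)c(Br)c2c(c1OCc1ccccc1)C[C@@H](OCc1ccccc1)[C@@H](c1cc(OCc3ccccc3)c(OCc3ccccc3)c(OCc3ccccc3)c1)O2 | intermediate
13 | 8-bromo-6-iodo-hexa-O-benzyl-(−)-epigallocatechin | Ic1c(OCc3ccccc3)c(Br)c2c(c1OCc1ccccc1)C[C@@H](OCc1ccccc1)[C@@H](c1cc(OCc3ccccc3)c(OCc3ccccc3)c(OCc3ccccc3)c1)O2 | intermediate
14 | (8-bromo-hexa-O-benzylepigallocatechin-6-yl)magnesium chloride (LiCl complex) | Cl[Mg]c1c(OCc3ccccc3)c(Br)c2c(c1OCc1ccccc1)C[C@@H](OCc1ccccc1)[C@@H](c1cc(OCc3ccccc3)c(OCc3ccccc3)c(OCc3ccccc3)c1)O2 | intermediate (not isolated)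
15 | chloromagnesium alkoxide of 8 | Cl[Mg]O[C@@H](c1cc(OCc2ccccc2)c(OCc2ccccc2)c(OCc2ccccc2)c1)[C@@H](OCc1ccccc1)C(=O)N(C)OC | intermediate (not isolated)
16 | (2R,3S)-2-(benzyloxy)-1-(8-bromo-hexa-O-benzylepigallocatechin-6-yl)-3-hydroxy-3-[3,4,5-tris(benzyloxy)phenyl]propan-1-one | O[C@@H](c1cc(OCc2ccccc2)c(OCc2ccccc2)c(OCc2ccccc2)c1)[C@@H](OCc1ccccc1)C(=O)c1c(OCc3ccccc3)c(Br)c2c(c1OCc1ccccc1)C[C@@H](OCc1ccccc1)[C@@H](c1cc(OCc3ccccc3)c(OCc3ccccc3)c(OCc3ccccc3)c1)O2 | intermediate
17 | (1RS,2R,3S)-2-(benzyloxy)-1-(8-bromo-hexa-O-benzylepigallocatechin-6-yl)-3-[3,4,5-tris(benzyloxy)phenyl]propane-1,3-diol | O[C@@H](c1cc(OCc2ccccc2)c(OCc2ccccc2)c(OCc2ccccc2)c1)[C@@H](OCc1ccccc1)C(O)c1c(OCc3ccccc3)c(Br)c2c(c1OCc1ccccc1)C[C@@H](OCc1ccccc1)[C@@H](c1cc(OCc3ccccc3)c(OCc3ccccc3)c(OCc3ccccc3)c1)O2 | intermediate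
18 | 3-O-(4-methylbenzenesulfonyl) derivative of 17 (tosylate on the ring B carbinol, C2) | Cc1ccc(cc1)S(=O)(=O)O[C@@H](c1cc(OCc2ccccc2)c(OCc2ccccc2)c(OCc2ccccc2)c1)[C@@H](OCc1ccccc1)C(O)c1c(OCc3ccccc3)c(Br)c2c(c1OCc1ccccc1)C[C@@H](OCc1ccccc1)[C@@H](c1cc(OCc3ccccc3)c(OCc3ccccc3)c(OCc3ccccc3)c1)O2 | intermediate (not isolated)
19 | (2R,3R,4RS)-3-(benzyloxy)-4-(8-bromo-hexa-O-benzylepigallocatechin-6-yl)-2-[3,4,5-tris(benzyloxy)phenyl]oxetane (2,3-trans) | O1[C@H](c2cc(OCc3ccccc3)c(OCc3ccccc3)c(OCc3ccccc3)c2)[C@@H](OCc3ccccc3)C1c1c(OCc3ccccc3)c(Br)c2c(c1OCc3ccccc3)C[C@@H](OCc3ccccc3)[C@@H](c1cc(OCc3ccccc3)c(OCc3ccccc3)c(OCc3ccccc3)c1)O2 | intermediate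
20 | 4-(benzyloxy)phenol | Oc1ccc(OCc2ccccc2)cc1 | starting material
21 | 4-(benzyloxy)-2,6-dibromophenol | Oc1c(Br)cc(OCc2ccccc2)cc1Br | intermediate
22 | [4-(benzyloxy)-2,6-dibromophenoxy]trimethylsilane | C[Si](C)(C)Oc1c(Br)cc(OCc2ccccc2)cc1Br | intermediate (not isolated)
23 | lithium 4-(benzyloxy)-2-bromo-6-(trimethylsilyl)phenolate | [Li+].[O-]c1c(Br)cc(OCc2ccccc2)cc1[Si](C)(C)C | intermediate (not isolated)
24 | 4-(benzyloxy)-2-bromo-6-(trimethylsilyl)phenyl trifluoromethanesulfonate | C[Si](C)(C)c1cc(OCc2ccccc2)cc(Br)c1OS(=O)(=O)C(F)(F)F | intermediate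
25 | 5-(benzyloxy)-3-bromobenzyne (5-(benzyloxy)-3-bromo-1,2-didehydrobenzene) | BrC1=CC(OCc2ccccc2)=CC#C1 | intermediate (not isolated)
26 | 5,8''-dibromo-undeca-O-benzyl-robinetinidol-(4α→6)-epigallocatechin | c1ccccc1COc1cc(Br)c2c(c1)O[C@H](c1cc(OCc3ccccc3)c(OCc3ccccc3)c(OCc3ccccc3)c1)[C@@H](OCc3ccccc3)[C@@H]2c1c(OCc3ccccc3)c(Br)c2c(c1OCc3ccccc3)C[C@@H](OCc3ccccc3)[C@@H](c1cc(OCc3ccccc3)c(OCc3ccccc3)c(OCc3ccccc3)c1)O2 | intermediate
27 | robinetinidol-(4α→6)-epigallocatechin, (2R,3R)-6-[(2R,3S,4S)-3,7-dihydroxy-2-(3,4,5-trihydroxyphenyl)chroman-4-yl]-2-(3,4,5-trihydroxyphenyl)chromane-3,5,7-triol | Oc1ccc2c(c1)O[C@H](c1cc(O)c(O)c(O)c1)[C@@H](O)[C@@H]2c1c(O)cc2c(c1O)C[C@@H](O)[C@@H](c1cc(O)c(O)c(O)c1)O2 | target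

## Step count and least certain steps

Total step count: 13. Longest linear sequence: 8 steps (steps 4, 5, 6, 7, 8, 9, 12, 13 from 9; equally steps 1, 2, 3, 7, 8, 9, 12, 13 from 1).

Step 12 (key step, proposed new method). What is most likely to go wrong is that the oxetane oxygen, flanked by two aryl-bearing carbons, is too shielded, so the short-lived aryne is consumed by attack of benzyl ether oxygens, by ene or cycloaddition reactions with the electron-rich rings, or by oligomerisation. If the zwitterion does form, proton transfer from C3–H to the aryl anion (elimination) or loss of bromide from the ortho-bromoaryl anion could outrun C–C bond formation. The fallback uses the established acid-promoted flavan-4-yl coupling with a bromine-blocked nucleophile. It sets out from 12 and rejoins the route at 27. Commercial (+)-dihydrorobinetin F1 would be benzylated on its four phenols (BnBr, K2CO3, DMF) to the 7,3',4',5'-tetra-O-benzyl ether F2. Reduction with NaBH4 would give the flavan-3,4-diol F3. Ionisation of F3 with TMSOTf in CH2Cl2 at low temperature in the presence of an excess of 12 should lead to capture of the C4 cation at C6'', the only free position of ring D, anti to the C3 hydroxyl. This would give the 8''-bromo decabenzyl ether with free upper 3-hydroxyl F4, and hydrogenolysis under the conditions of step 13 would give 27.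

Step 9. The likely failures are ionisation of the para-alkoxybenzylic C2 tosylate before the four-membered ring closes, with loss of configuration at C2, and base-induced fragmentation of the 1,3-alkoxide sulfonate (Grob fragmentation to an aryl aldehyde and an enol ether). The fallback sets out from 17 and returns at 19: a redox cyclodehydration under Mitsunobu conditions (PPh3, DIAD, toluene, 0 °C → rt). The less hindered C2 hydroxyl becomes an oxyphosphonium group and is displaced with inversion by the neutral C4 hydroxyl, so neither a sulfonate nor a free alkoxide is present. It makes no new compound (F0).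

Step 7. The likely failure is slow acylation by the doubly ortho-substituted aryl Grignard reagent, so that enolisation of the amide (epimerisation at C3) or retro-aldol cleavage of the magnesium aldolate competes; retro-aldol cleavage of 16 during work-up is a further risk. The fallback sets out from 8 and returns at 17, bypassing 16 and step 8. Silylation (Et3SiCl, imidazole) would give the triethylsilyl ether F5 and reduction with DIBAL-H the aldehyde F6. Addition of 14 to this more electrophilic carbonyl would give the silyl-protected carbinol F7 directly (either C4 epimer is acceptable), and Bu4NF would release 17.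

Step 13. The likely failures are incomplete cleavage of eleven benzyl ethers as bromide and the adsorbing polyphenol slow the catalyst, and acid-induced cleavage of the C4–C6'' bond if the buffering is insufficient. The fallback sets out from 26 and returns at 27. Both bromines would first be removed by bromine–lithium exchange (n-BuLi, THF, −78 °C) and protonation (MeOH) to give the halogen-free undecabenzyl ether F8. F8 would then be hydrogenolysed (H2, Pd(OH)2/C, THF/MeOH) in a neutral medium in which no HBr arises.

## Further compounds

F1 | step 12 | (+)-dihydrorobinetin, (2R,3R)-3,7-dihydroxy-2-(3,4,5-trihydroxyphenyl)chroman-4-one | Oc1ccc2c(c1)O[C@H](c1cc(O)c(O)c(O)c1)[C@@H](O)C2=O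
F2 | step 12 | 7,3',4',5'-tetra-O-benzyl-(+)-dihydrorobinetin | c1ccccc1COc1ccc2c(c1)O[C@H](c1cc(OCc3ccccc3)c(OCc3ccccc3)c(OCc3ccccc3)c1)[C@@H](O)C2=O
F3 | step 12 | (2R,3S)-7-(benzyloxy)-2-[3,4,5-tris(benzyloxy)phenyl]chromane-3,4-diol (C4 epimers) | c1ccccc1COc1ccc2c(c1)O[C@H](c1cc(OCc3ccccc3)c(OCc3ccccc3)c(OCc3ccccc3)c1)[C@@H](O)C2O
F4 | step 12 | 8''-bromo-deca-O-benzyl-robinetinidol-(4α→6)-epigallocatechin with free upper 3-hydroxyl | c1ccccc1COc1ccc2c(c1)O[C@H](c1cc(OCc3ccccc3)c(OCc3ccccc3)c(OCc3ccccc3)c1)[C@@H](O)[C@@H]2c1c(OCc3ccccc3)c(Br)c2c(c1OCc3ccccc3)C[C@@H](OCc3ccccc3)[C@@H](c1cc(OCc3ccccc3)c(OCc3ccccc3)c(OCc3ccccc3)c1)O2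
F0 | step 9 | none | none
F5 | step 7 | (2R,3S)-2-(benzyloxy)-N-methoxy-N-methyl-3-(triethylsilyloxy)-3-[3,4,5-tris(benzyloxy)phenyl]propanamide | CC[Si](CC)(CC)O[C@@H](c1cc(OCc2ccccc2)c(OCc2ccccc2)c(OCc2ccccc2)c1)[C@@H](OCc1ccccc1)C(=O)N(C)OC
F6 | step 7 | (2R,3S)-2-(benzyloxy)-3-(triethylsilyloxy)-3-[3,4,5-tris(benzyloxy)phenyl]propanal | CC[Si](CC)(CC)O[C@@H](c1cc(OCc2ccccc2)c(OCc2ccccc2)c(OCc2ccccc2)c1)[C@@H](OCc1ccccc1)C=O
F7 | step 7 | 3-O-triethylsilyl ether of 17 (silyl group on the ring B carbinol oxygen; C4 epimers) | CC[Si](CC)(CC)O[C@@H](c1cc(OCc2ccccc2)c(OCc2ccccc2)c(OCc2ccccc2)c1)[C@@H](OCc1ccccc1)C(O)c1c(OCc3ccccc3)c(Br)c2c(c1OCc1ccccc1)C[C@@H](OCc1ccccc1)[C@@H](c1cc(OCc3ccccc3)c(OCc3ccccc3)c(OCc3ccccc3)c1)O2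
F8 | step 13 | undeca-O-benzyl-robinetinidol-(4α→6)-epigallocatechin (no halogen) | c1ccccc1COc1ccc2c(c1)O[C@H](c1cc(OCc3ccccc3)c(OCc3ccccc3)c(OCc3ccccc3)c1)[C@@H](OCc3ccccc3)[C@@H]2c1c(OCc3ccccc3)cc2c(c1OCc3ccccc3)C[C@@H](OCc3ccccc3)[C@@H](c1cc(OCc3ccccc3)c(OCc3ccccc3)c(OCc3ccccc3)c1)O2
A1 | alternative 1 | deca-O-benzyl ether of the target with free lower 3-hydroxyl | c1ccccc1COc1ccc2c(c1)O[C@H](c1cc(OCc3ccccc3)c(OCc3ccccc3)c(OCc3ccccc3)c1)[C@@H](OCc3ccccc3)[C@@H]2c1c(OCc3ccccc3)cc2c(c1OCc3ccccc3)C[C@@H](O)[C@@H](c1cc(OCc3ccccc3)c(OCc3ccccc3)c(OCc3ccccc3)c1)O2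
A2 | alternative 1 | benzylated upper unit bearing at C4 a 2,4-bis(benzyloxy)-6-hydroxyphenyl ring with a cis-(2-aryloxiranyl)methyl group at its 3-position | c1ccccc1COc1ccc2c(c1)O[C@H](c1cc(OCc3ccccc3)c(OCc3ccccc3)c(OCc3ccccc3)c1)[C@@H](OCc3ccccc3)[C@@H]2c1c(OCc3ccccc3)cc(O)c(c1OCc1ccccc1)C[C@H]1O[C@H]1c1cc(OCc3ccccc3)c(OCc3ccccc3)c(OCc3ccccc3)c1
A3 | alternative 2 | all-trans 3-(pinacolboryl)-2,4-diarylchroman carrying the 8-bromo-hexa-O-benzyl lower unit | c1ccccc1COc1ccc2c(c1)O[C@H](c1cc(OCc3ccccc3)c(OCc3ccccc3)c(OCc3ccccc3)c1)[C@@H](B3OC(C)(C)C(C)(C)O3)[C@@H]2c1c(OCc3ccccc3)c(Br)c2c(c1OCc3ccccc3)C[C@@H](OCc3ccccc3)[C@@H](c1cc(OCc3ccccc3)c(OCc3ccccc3)c(OCc3ccccc3)c1)O2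
A4 | alternative 2 | 5-(benzyloxy)-2-[hydroxy(8-bromo-hexa-O-benzylepigallocatechin-6-yl)methyl]phenol (carbinol epimers) | Oc1cc(OCc2ccccc2)ccc1C(O)c1c(OCc3ccccc3)c(Br)c2c(c1OCc1ccccc1)C[C@@H](OCc1ccccc1)[C@@H](c1cc(OCc3ccccc3)c(OCc3ccccc3)c(OCc3ccccc3)c1)O2
A5 | alternative 2 | (E)-4,4,5,5-tetramethyl-2-{2-[3,4,5-tris(benzyloxy)phenyl]vinyl}-1,3,2-dioxaborolane | CC1(C)OB(/C=C/c2cc(OCc3ccccc3)c(OCc3ccccc3)c(OCc3ccccc3)c2)OC1(C)C
A6 | alternative 3 | 8''-bromo-undeca-O-benzyl-robinetinidol-(4α→6)-epigallocatechin | c1ccccc1COc1ccc2c(c1)O[C@H](c1cc(OCc3ccccc3)c(OCc3ccccc3)c(OCc3ccccc3)c1)[C@@H](OCc3ccccc3)[C@@H]2c1c(OCc3ccccc3)c(Br)c2c(c1OCc3ccccc3)C[C@@H](OCc3ccccc3)[C@@H](c1cc(OCc3ccccc3)c(OCc3ccccc3)c(OCc3ccccc3)c1)O2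
A7 | alternative 3 | acyclic C4 carbinol with a 3-(benzyloxy)phenyl ether at C2 (C4 epimers) | c1ccccc1COc1cccc(c1)O[C@H](c1cc(OCc3ccccc3)c(OCc3ccccc3)c(OCc3ccccc3)c1)[C@@H](OCc3ccccc3)C(O)c1c(OCc3ccccc3)c(Br)c2c(c1OCc3ccccc3)C[C@@H](OCc3ccccc3)[C@@H](c1cc(OCc3ccccc3)c(OCc3ccccc3)c(OCc3ccccc3)c1)O2
A8 | alternative 3 | 3-(benzyloxy)phenol | Oc1cccc(OCc2ccccc2)c1
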